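**Retrosynthetic overview**

1. Feature: in both 2-quinolones the pyridone bond q-C3=q-C4 is also the C=C of a cyclic enol ether (O–q-C4=q-C3 of the fused pyran A and of the bridged pyran B). A benzene ring on q-C4 with an ortho N=C=O therefore completes a C=N/C=C/C=C six-electron array, and closing q-C2–q-C3 makes each pyridone: 25 ⇐ 24 (two N–Me) ⇐ bis(acyl azide) 21.
2. 21 ⇐ bis(enol ether) diester 19 ⇐ twofold Suzuki coupling on the bis(ketene acetal phosphate) 17 of bis-lactone 16 (lactone C=O carbons become q-C4, α-CH2 carbons become q-C3).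
3. 16 ⇐ lactone B (C3 arm onto C1, iodolactonisation) ⇐ lactone A (C5 arm onto C8, oxymercuration) ⇐ diene 11. The two CH2CO arms become mirror-related once the ring alkene is consumed, so ring A is closed while they still differ (acid against tert-butyl ester), and no tertiary C–O bond is ionised afterwards.
4. 11 ⇐ (R)-carvone 1: C3 arm by α′-alkylation; Wharton transposition and oxidation move the ketone to C6; C5 arm by a second α′-alkylation; Kabalka reduction deletes the ketone.
5. Ring order: carbocycle (from 1) → lactone/pyran A → lactone/pyran B → both pyridone rings in one operation → N-methylation.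

Key step: step 15

Numbering: the carbocycle is numbered as a p-menthane throughout (C1 methyl-bearing, C4 carrying C8, the isopropenyl and later CMe2–O carbon); quinolone atoms carry the prefix q.

Remark: the oxirane of 4 and the carbinol of 5 are drawn anti to the isopropenyl group by analogy with carvone itself; both centres are erased in steps 3 and 4, so the route does not depend on this assignment.

**Route**

Step 1
Reactants: 1 (R)-(−)-carvone; 2 tert-butyl bromoacetate
Product: 3 tert-butyl 2-[(1S,6R)-3-methyl-2-oxo-6-(prop-1-en-2-yl)cyclohex-3-en-1-yl]acetate (C3 arm trans to the C4 isopropenyl group)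
Conditions: LiN(iPr)2, THF, −78 °C; then 2, DMPU, −78 → −30 °C
Reagents that add atoms: none
Why: Kinetic deprotonation of the enone at the α′ carbon C3 and SN2 alkylation of the enolate by the α-bromo ester (ketone enolate alkylation) should place the arm anti to the neighbouring C4 isopropenyl group, as is usual for carvone enolates, and the new centre is epimerisable toward this trans isomer.

Step 2
Reactants: 3
Product: 4 tert-butyl 2-[1-methyl-2-oxo-4-(prop-1-en-2-yl)-7-oxabicyclo[4.1.0]heptan-3-yl]acetate (C1–C6 oxirane anti to the isopropenyl group)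
Conditions: 30% H2O2, NaOH (cat.), MeOH, 0 °C
Reagents that add atoms: hydrogen peroxide, OO
Why: Weitz–Scheffer nucleophilic epoxidation attacks only the electron-poor enone C1=C6 bond (isopropenyl untouched), from the face anti to the isopropenyl group, and the two new oxirane centres are temporary.

Step 3
Reactants: 4
Product: 5 tert-butyl 2-[4-hydroxy-3-methyl-6-(prop-1-en-2-yl)cyclohex-2-en-1-yl]acetate (p-menthane 6-ol with C1=C2 alkene; hydroxyl anti to isopropenyl)
Conditions: N2H4·H2O, AcOH (cat.), MeOH, 0 °C → rt
Reagents that add atoms: none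
Why: Wharton transposition, in which the hydrazone of the α,β-epoxy ketone fragments with loss of N2, should move oxygen from C2 to C6 and the alkene to C1=C2, the carbinol centre keeping the oxirane configuration (erased in step 4).

Step 4
Reactants: 5
Product: 6 tert-butyl 2-[3-methyl-4-oxo-6-(prop-1-en-2-yl)cyclohex-2-en-1-yl]acetate (transposed enone, ketone on C6)
Conditions: Dess–Martin periodinane, CH2Cl2, rt
Reagents that add atoms: none
Why: Dess–Martin oxidation of the secondary allylic alcohol gives the transposed enone, in which C5 has become the α′ carbon, without touching the isopropenyl group or the ester.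

Step 5
Reactants: 6; 7 methyl bromoacetate
Product: 8 methyl 2-[5-(2-tert-butoxy-2-oxoethyl)-3-methyl-2-oxo-6-(prop-1-en-2-yl)cyclohex-3-en-1-yl]acetate (C3 and C5 arms both trans to the C4 isopropenyl group)
Conditions: LiN(iPr)2, THF, −78 °C; then 7, DMPU, −78 → −30 °C; then NaOMe (cat.), MeOH, 0 °C → rt
Reagents that add atoms: none
Why: A second kinetic α′-enolate alkylation (the ketone is far more acidic than the tert-butyl ester) should add the arm to C5 anti to the C4 isopropenyl group, and because C5 is enolisable the methoxide equilibration should drive any epimer to the all-trans, all-equatorial 3,4,5-arrangement.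

Step 6
Reactants: 8
Product: 9 N-tosylhydrazone of 8 at the ring ketone (C6)
Conditions: TsNHNH2, AcOH (cat.), EtOH, 50 °C
Reagents that add atoms: p-toluenesulfonohydrazide, Cc1ccc(cc1)S(=O)(=O)NN
Why: Acid-catalysed condensation of the conjugated ketone with tosylhydrazide gives the hydrazone needed for reductive transposition, with no stereocentre formed.

Step 7
Reactants: 9
Product: 11 methyl 2-[5-(2-tert-butoxy-2-oxoethyl)-3-methyl-6-(prop-1-en-2-yl)cyclohex-2-en-1-yl]acetate, via allylic diazene 10 (not isolated)
Conditions: catecholborane, CHCl3, 0 °C; then NaOAc·3H2O, 60 °C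
Reagents that add atoms: none
Why: Kabalka reductive transposition: catecholborane reduces the C=N bond, acetate-induced loss of sulfinate gives diazene 10, and this expels N2 by retro-ene hydrogen transfer to C2, so the ketone oxygen is removed, the alkene moves to C1=C6 and C2 becomes CH2.

Step 8
Reactants: 11
Product: 12 2-[5-(2-tert-butoxy-2-oxoethyl)-3-methyl-6-(prop-1-en-2-yl)cyclohex-2-en-1-yl]acetic acid (free acid on the C5 arm only)
Conditions: LiOH·H2O, THF/MeOH/H2O, 0 °C → rt; then 1 M HCl to pH 3, 0 °C
Reagents that add atoms: lithium hydroxide, [Li+].[OH-]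
Why: Saponification tells the two arms apart because hydroxide cleaves the unhindered methyl ester while the tert-butyl ester is inert.

Step 9
Reactants: 12
Product: 14 tert-butyl 2-[1,1,6-trimethyl-3-oxo-3,4,4a,7,8,8a-hexahydro-1H-isochromen-8-yl]acetate (lactone A; trans-fused), via organomercurial lactone 13 (not isolated)
Conditions: Hg(OAc)2, CH2Cl2, 0 °C → rt; then NaBH4, aq NaHCO3, THF, 0 °C
Reagents that add atoms: mercury diacetate, CC(=O)O[Hg]OC(C)=O (its atoms are held in 13 and leave again on reduction)
Why: Oxymercuration-type lactonisation: Hg(OAc)2 reacts faster with the 1,1-disubstituted isopropenyl alkene than with the trisubstituted ring alkene, the only free carboxyl (C5 arm) opens the mercurinium ion at tertiary C8 (Markovnikov, six-membered ring, trans-fused because the arm is already trans to C8), and borohydride then replaces mercury by hydrogen so the transient C8 centre becomes CMe2.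

Step 10
Reactants: 14
Product: 15 iodo bis-lactone (lactone B closed from the C3 arm onto C1; iodine on C6 anti to the new C1–O bond)
Conditions: I2, NaHCO3, MeCN (dry), 0 °C → rt, dark
Reagents that add atoms: iodine, II
Why: Iodolactonisation with a tert-butyl ester as internal nucleophile: the ester carbonyl oxygen of the C3 arm opens the iodonium ion of the C1=C6 alkene at tertiary C1 (6-exo, Markovnikov) with loss of isobutene, so the C1–O bond must form on the face of the C3 arm (methyl anti), under non-acidic kinetic conditions that leave the C8–O bond of lactone A alone.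

Step 11
Reactants: 15
Product: 16 bis-lactone (δ-lactone A trans-fused at C4–C5 with O on C8; δ-lactone B bridging C3 and C1 with O on C1)
Conditions: Bu3SnH, AIBN (cat.), PhMe, 80 °C
Reagents that add atoms: none
Why: Radical chain deiodination replaces the secondary iodide by hydrogen and erases the C6 centre without affecting either lactone.

Step 12
Reactants: 16
Product: 17 bis(ketene acetal diphenyl phosphate) of 16
Conditions: KN(SiMe3)2, (PhO)2P(O)Cl, THF/DMPU, −78 °C
Reagents that add atoms: diphenyl chlorophosphate, O=P(Cl)(Oc1ccccc1)Oc1ccccc1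
Why: Double enolisation of the two δ-lactones with in-situ O-phosphorylation gives the ketene acetal phosphates (the usual lactone-to-enol-phosphate activation); neither enol double bond lies at a bridgehead and no stereocentre changes.

Step 13
Reactants: 17; 18 2-(methoxycarbonyl)phenylboronic acid
Product: 19 bis(enol ether) diester (fused and bridged dihydropyrans each carrying a 2-(methoxycarbonyl)phenyl group on q-C4)
Conditions: 18, Pd(PPh3)4 (cat.), aq Na2CO3, DME, 80 °C
Reagents that add atoms: none
Why: Twofold Suzuki–Miyaura coupling of the ketene acetal phosphates (oxidative addition of zerovalent palladium into the C–O bond, transmetalation, reductive elimination) installs the aryl group on each enol-ether carbon q-C4.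

Step 14
Reactants: 19
Product: 21 bis(acyl azide): fused and bridged dihydropyrans each bearing a 2-(azidocarbonyl)phenyl group on q-C4, via dipotassium dicarboxylate 20 (not isolated)
Conditions: KOSiMe3, THF, rt; then (PhO)2P(O)N3, DMF, 0 °C → rt
Reagents that add atoms: potassium trimethylsilanolate, C[Si](C)(C)[O-].[K+]; diphenylphosphoryl azide, O=P(N=[N+]=[N-])(Oc1ccccc1)Oc1ccccc1
Why: Silanolate cleavage of the methyl esters gives the dry dicarboxylate 20 without exposing the acid-labile enol ethers to a free ortho-carboxylic acid, and the carboxylates then attack diphenylphosphoryl azide to give mixed anhydrides that azide converts into the aroyl azides (Shioiri acyl azide synthesis).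

Step 15
Reactants: 21
Product: 24 N,N′-didemethyl paraensidimerin C, via bis(isocyanate) 22 (not isolated), via bis(3H-quinolin-2-one) tautomer 23 (not isolated)
Conditions: o-dichlorobenzene (dry, 0.01 M), 110 °C, then 170 °C
Reagents that add atoms: none
Why: Each aroyl azide loses N2 with concerted 1,2-shift of the aryl group to nitrogen (Curtius rearrangement), forming both aryl–N bonds and the bis(isocyanate) 22. In each half the isocyanate C=N, the arene C=C and the enol-ether q-C3=q-C4 bond then make up a 1-aza-hexatriene that closes thermally by disrotatory 6π electrocyclisation, joining the isocyanate carbon (q-C2) to the nucleophilic enol-ether carbon q-C3; the closest known reaction type is the thermal cyclisation of 2-alkenylaryl isocyanates to quinolin-2(1H)-ones, here helped by the donor oxygen on q-C4. The pyridone ring of quinolone A and that of quinolone B are both closed in this electrocyclic mode, giving the non-aromatic tautomer 23, which regains its benzene rings by shift of each q-C3 hydrogen to nitrogen. No lasting stereocentre is made (the sp3 q-C3 centres of 23 vanish on tautomerisation) and the four carbocycle centres are spectators. The step needs chemoselectivity only: intramolecular closure must beat intermolecular isocyanate chemistry, which high dilution, a dry aprotic solvent and the ortho placement of N=C=O next to an electron-rich alkene should secure, and because the medium is neutral neither tertiary C–O bond ionises, so C8 keeps the oxygen of pyran A and C1 that of pyran B.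

Step 16
Reactants: 24
Product: 25 paraensidimerin C
Conditions: MeI, K2CO3, DMF, rt
Reagents that add atoms: iodomethane, CI
Why: N-Alkylation of the two 2-quinolone (lactam) anions with iodomethane under carbonate base in a dipolar aprotic solvent, which favours nitrogen over oxygen, should methylate both lactam nitrogens to give the target.

**Compound list**

1 | (R)-(−)-carvone, (5R)-2-methyl-5-(prop-1-en-2-yl)cyclohex-2-en-1-one | C=C(C)[C@@H]1CC=C(C)C(=O)C1 | starting material
2 | tert-butyl bromoacetate | CC(C)(C)OC(=O)CBr | starting material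
3 | tert-butyl 2-[(1S,6R)-3-methyl-2-oxo-6-(prop-1-en-2-yl)cyclohex-3-en-1-yl]acetate | C=C(C)[C@@H]1CC=C(C)C(=O)[C@H]1CC(=O)OC(C)(C)C | intermediate
4 | tert-butyl 2-[1-methyl-2-oxo-4-(prop-1-en-2-yl)-7-oxabicyclo[4.1.0]heptan-3-yl]acetate, oxirane anti to isopropenyl | C=C(C)[C@@H]1C[C@H]2O[C@@]2(C)C(=O)[C@H]1CC(=O)OC(C)(C)C | intermediate
5 | tert-butyl 2-[4-hydroxy-3-methyl-6-(prop-1-en-2-yl)cyclohex-2-en-1-yl]acetate, hydroxyl anti to isopropenyl | C=C(C)[C@@H]1C[C@@H](O)C(C)=C[C@H]1CC(=O)OC(C)(C)C | intermediate
6 | tert-butyl 2-[3-methyl-4-oxo-6-(prop-1-en-2-yl)cyclohex-2-en-1-yl]acetate | C=C(C)[C@@H]1CC(=O)C(C)=C[C@H]1CC(=O)OC(C)(C)C | intermediate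
7 | methyl bromoacetate | COC(=O)CBr | starting material
8 | methyl 2-[5-(2-tert-butoxy-2-oxoethyl)-3-methyl-2-oxo-6-(prop-1-en-2-yl)cyclohex-3-en-1-yl]acetate, both arms trans to isopropenyl | C=C(C)[C@@H]1[C@@H](CC(=O)OC)C(=O)C(C)=C[C@H]1CC(=O)OC(C)(C)C | intermediate
9 | N-tosylhydrazone of 8 | C=C(C)[C@@H]1[C@@H](CC(=O)OC)C(=NNS(=O)(=O)c2ccc(C)cc2)C(C)=C[C@H]1CC(=O)OC(C)(C)C | intermediate
10 | allylic diazene on C6 (configuration at C6 not defined) | C=C(C)[C@@H]1[C@@H](CC(=O)OC)C(N=N)C(C)=C[C@H]1CC(=O)OC(C)(C)C | intermediate (not isolated)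
11 | methyl 2-[5-(2-tert-butoxy-2-oxoethyl)-3-methyl-6-(prop-1-en-2-yl)cyclohex-2-en-1-yl]acetate | C=C(C)[C@@H]1[C@@H](CC(=O)OC)C=C(C)C[C@H]1CC(=O)OC(C)(C)C | intermediate
12 | 2-[5-(2-tert-butoxy-2-oxoethyl)-3-methyl-6-(prop-1-en-2-yl)cyclohex-2-en-1-yl]acetic acid | C=C(C)[C@@H]1[C@@H](CC(=O)O)C=C(C)C[C@H]1CC(=O)OC(C)(C)C | intermediate
13 | lactone A carrying CH2HgOAc on C8 (configuration at C8 not defined) | C2C(=O)OC(C)(C[Hg]OC(C)=O)[C@@H]1[C@@H]2C=C(C)C[C@H]1CC(=O)OC(C)(C)C | intermediate (not isolated)
14 | tert-butyl 2-[1,1,6-trimethyl-3-oxo-3,4,4a,7,8,8a-hexahydro-1H-isochromen-8-yl]acetate, trans-fused lactone A | C2C(=O)OC(C)(C)[C@@H]1[C@@H]2C=C(C)C[C@H]1CC(=O)OC(C)(C)C | intermediate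
15 | iodo bis-lactone, iodine on C6 anti to the C1–O bond | C2C(=O)OC(C)(C)[C@@H]1[C@@H]2[C@H](I)[C@]2(C)C[C@H]1CC(=O)O2 | intermediate
16 | bis-lactone (lactone A fused at C4–C5, lactone B bridging C3 and C1) | C2C(=O)OC(C)(C)[C@@H]1[C@@H]2C[C@]2(C)C[C@H]1CC(=O)O2 | intermediate
17 | bis(ketene acetal diphenyl phosphate) of 16 | C2=C(OP(=O)(Oc3ccccc3)Oc3ccccc3)OC(C)(C)[C@@H]1[C@@H]2C[C@]2(C)C[C@H]1C=C(OP(=O)(Oc1ccccc1)Oc1ccccc1)O2 | intermediate
18 | 2-(methoxycarbonyl)phenylboronic acid | COC(=O)c1ccccc1B(O)O | starting material
19 | bis(enol ether) diester, 2-(methoxycarbonyl)phenyl on each q-C4 | C2=C(c3ccccc3C(=O)OC)OC(C)(C)[C@@H]1[C@@H]2C[C@]2(C)C[C@H]1C=C(c1ccccc1C(=O)OC)O2 | intermediate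
20 | dipotassium dicarboxylate of 19 | C2=C(c3ccccc3C(=O)[O-])OC(C)(C)[C@@H]1[C@@H]2C[C@]2(C)C[C@H]1C=C(c1ccccc1C(=O)[O-])O2.[K+].[K+] | intermediate (not isolated)
21 | bis(acyl azide), 2-(azidocarbonyl)phenyl on each q-C4 | C2=C(c3ccccc3C(=O)N=[N+]=[N-])OC(C)(C)[C@@H]1[C@@H]2C[C@]2(C)C[C@H]1C=C(c1ccccc1C(=O)N=[N+]=[N-])O2 | intermediate
22 | bis(isocyanate), 2-isocyanatophenyl on each q-C4 | C2=C(c3ccccc3N=C=O)OC(C)(C)[C@@H]1[C@@H]2C[C@]2(C)C[C@H]1C=C(c1ccccc1N=C=O)O2 | intermediate (not isolated)
23 | bis(3H-quinolin-2-one) tautomer (q-C3 centres not defined) | O=C1N=C3C=CC=CC3=C(C12)OC(C)(C)[C@@H]1[C@@H]2C[C@]2(C)C[C@H]1C1C(=O)N=C3C=CC=CC3=C1O2 | intermediate (not isolated)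
24 | N,N′-didemethyl paraensidimerin C | [nH]1c(=O)c2c(c3ccccc31)OC(C)(C)[C@@H]1[C@@H]2C[C@]2(C)C[C@H]1c1c(c3ccccc3[nH]c1=O)O2 | intermediate
25 | paraensidimerin C | Cn1c(=O)c2c(c3ccccc31)OC(C)(C)[C@@H]1[C@@H]2C[C@]2(C)C[C@H]1c1c(c3ccccc3n(C)c1=O)O2 | target

**Step count and risk**

Total steps: 16. Longest linear sequence: 16 steps (1 → 25).

Steps most likely to fail:

Step 15. The acyl azide or the isocyanate may be diverted before ring closure. Possible diversions are dipolar addition of the electron-poor azide to the enol ether, hydrolysis and urea formation, and isocyanate dimerisation; the hindered trisubstituted enol ether may also close too slowly at a temperature the bis(enol ether) tolerates. The fallback builds the q-C2–q-C3 bond first and the aryl–N bond last, and sets out from 17. Suzuki coupling with 2-chlorophenylboronic acid (Pd(PPh3)4, aq Na2CO3, DME) would give the bis(2-chlorophenyl) bis(enol ether) F1. Chlorosulfonyl isocyanate (CH2Cl2, −78 °C) would acylate each enol ether at q-C3 to the bis(N-chlorosulfonyl carboxamide) F2, and aqueous Na2SO3/NaHCO3 would hydrolyse it to the bis(primary carboxamide) F3. Intramolecular Buchwald–Hartwig amidation (Pd(OAc)2, Xantphos, Cs2CO3, dioxane, 100 °C) would then close both N1–C8a bonds and return to the route at 24.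

Step 10. Closure of the bridged ring forces the carbocycle out of its chair, so the ester carbonyl may be too slow a nucleophile; the iodonium ion could then revert or be intercepted, and acid released on loss of the tert-butyl group could ionise the C8–O bond and mix which arm sits on C8. The fallback uses a free carboxylic acid and reversible Markovnikov oxymercuration, and sets out from 14. Me3SiOTf with 2,6-lutidine (CH2Cl2, 0 °C, aqueous work-up) would cleave the tert-butyl ester to the lactone A acid F4. Hg(O2CCF3)2 (CH2Cl2) would close the bridged ring to the organomercurial bis-lactone F5, and NaBH4 would reduce it directly to 16, so that 15 is bypassed.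

Step 13. Protodeboronation of the ortho-ester boronic acid and hydrolysis of the ketene acetal phosphates in the aqueous base may outrun the double transmetalation. The fallback is an anhydrous Negishi coupling and sets out from 17. Zinc insertion into methyl 2-iodobenzoate (Zn dust, LiCl, THF) would give 2-(methoxycarbonyl)phenylzinc iodide F6, which with Pd(PPh3)4 in THF at 50 °C would couple at both phosphates and return to the route at 19.

**Further compounds**

F1 | step 15 | bis(2-chlorophenyl) bis(enol ether) | C2=C(c3ccccc3Cl)OC(C)(C)[C@@H]1[C@@H]2C[C@]2(C)C[C@H]1C=C(c1ccccc1Cl)O2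
F2 | step 15 | bis(N-chlorosulfonyl carboxamide) | C2(C(=O)NS(=O)(=O)Cl)=C(c3ccccc3Cl)OC(C)(C)[C@@H]1[C@@H]2C[C@]2(C)C[C@H]1C(C(=O)NS(=O)(=O)Cl)=C(c1ccccc1Cl)O2
F3 | step 15 | bis(primary carboxamide) | C2(C(N)=O)=C(c3ccccc3Cl)OC(C)(C)[C@@H]1[C@@H]2C[C@]2(C)C[C@H]1C(C(N)=O)=C(c1ccccc1Cl)O2
F4 | step 10 | lactone A acid | C2C(=O)OC(C)(C)[C@@H]1[C@@H]2C=C(C)C[C@H]1CC(=O)O
F5 | step 10 | organomercurial bis-lactone | C2C(=O)OC(C)(C)[C@@H]1[C@@H]2[C@H]([Hg]OC(=O)C(F)(F)F)[C@]2(C)C[C@H]1CC(=O)O2
F6 | step 13 | 2-(methoxycarbonyl)phenylzinc iodide | COC(=O)c1ccccc1[Zn]I
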